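The seven-membered ring is cut at its two aryl–methine bonds: benzofuran C4–Ca (Ca bears the 2-hydroxy-5-formylphenyl group) and resorcinol-ring C2–Cb (Cb bears the 4-hydroxyphenyl group). Both are made in one copper-catalysed arylative (5+2) annulation: the C4 aryl(mesityl)iodonium salt of an enantiopure trans-2,3-diaryl-2,3-dihydrobenzofuran delivers its aryl group to Ca of an (E)-stilbene, and the 4-methoxybenzylic cation so formed at Cb is trapped by the neighbouring dimethoxyphenyl ring (ring B) on furan C3. The step exploits the para-oxygenated aryl on Cb, the electron-rich C2 of ring B and the rigid C4/C3 geometry. The dihydrobenzofuran arises from an o-quinone methide and a chiral sulfur ylide.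

Key step: step 11

Assumption: the chiral sulfonium ylide is taken to show the same facial preference towards the o-quinone methide as in its aldehyde epoxidations; if the sense proves opposite, the (2R,5R)-sulfide from (2S,5S)-hexane-2,5-diol is used instead.

Step 1
Reactants: 1 2-bromo-4,6-dimethoxybenzaldehyde
Product: 2 2-bromo-6-hydroxy-4-methoxybenzaldehyde
Conditions: BCl3 (1.1 equiv), CH2Cl2, −78 to 0 °C; then H2O
Reagents that add atoms: none
Why: BCl3 chelates between the formyl oxygen and the ortho methoxy group, so only the methyl ether next to the aldehyde should be cleaved (chelation-controlled Lewis acid ether cleavage).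

Step 2
Reactants: 2 2-bromo-6-hydroxy-4-methoxybenzaldehyde; 3 3,5-dimethoxyphenylmagnesium chloride (2.2 equiv, THF solution)
Product: 4 rac-3-bromo-2-[(3,5-dimethoxyphenyl)(hydroxy)methyl]-5-methoxyphenol
Conditions: THF, 0 °C to rt; aq. NH4Cl
Reagents that add atoms: none
Why: Grignard 1,2-addition to the aldehyde after the first equivalent has deprotonated the phenol; the aryl bromide is inert at this temperature and the racemic carbinol centre is erased in step 7.

Step 3
Reactants: 4 rac-3-bromo-2-[(3,5-dimethoxyphenyl)(hydroxy)methyl]-5-methoxyphenol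
Product: 5 rac-3-bromo-2-[(3,5-dimethoxyphenyl)(4-methylbenzenesulfonyl)methyl]-5-methoxyphenol
Conditions: TolSO2Na, HCO2H/H2O, rt
Reagents that add atoms: sodium 4-methylbenzenesulfinate, Cc1ccc(cc1)S(=O)[O-].[Na+]
Why: Acid ionises the doubly activated benzhydrol and the soft sulfinate captures the cation at sulfur (SN1 sulfinate alkylation), giving a base-triggered o-quinone methide precursor.

Step 4
Reactants: 6 (2R,5R)-hexane-2,5-diol
Product: 7 (2R,5R)-hexane-2,5-diyl dimethanesulfonate
Conditions: MsCl, Et3N, CH2Cl2, 0 °C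
Reagents that add atoms: methanesulfonyl chloride, CS(=O)(=O)Cl
Why: O-Sulfonylation of both secondary alcohols with retention at carbon.

Step 5
Reactants: 7 (2R,5R)-hexane-2,5-diyl dimethanesulfonate
Product: 8 (2S,5S)-2,5-dimethylthiolane
Conditions: Na2S·9H2O, EtOH/H2O, 50 °C
Reagents that add atoms: sodium sulfide, [Na+].[Na+].[S-2]
Why: Double SN2 displacement by sulfide closes the thiolane with inversion at both centres, turning (R,R) into (S,S).

Step 6
Reactants: 8 (2S,5S)-2,5-dimethylthiolane; 9 4-methoxybenzyl bromide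
Product: 10 (2S,5S)-1-(4-methoxybenzyl)-2,5-dimethylthiolan-1-ium tetrafluoroborate
Conditions: AgBF4, CH2Cl2, 0 °C to rt
Reagents that add atoms: silver tetrafluoroborate, [Ag+].F[B-](F)(F)F
Why: S-Alkylation of the sulfide by the benzylic bromide, driven by precipitation of AgBr; sulfur lies on the C2 axis, so no new stereocentre arises.

Step 7
Reactants: 5 rac-3-bromo-2-[(3,5-dimethoxyphenyl)(4-methylbenzenesulfonyl)methyl]-5-methoxyphenol; 10 (2S,5S)-1-(4-methoxybenzyl)-2,5-dimethylthiolan-1-ium tetrafluoroborate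
Product: 12 (2S,3S)-4-bromo-3-(3,5-dimethoxyphenyl)-6-methoxy-2-(4-methoxyphenyl)-2,3-dihydro-1-benzofuran, via o-quinone methide 11 (not isolated)
Conditions: Cs2CO3 (3 equiv), MeCN, 0 °C to rt
Reagents that add atoms: none
Why: Base-induced loss of sulfinate gives o-quinone methide 11, the chiral benzylic sulfonium ylide adds in conjugate fashion and the phenoxide displaces the sulfide by SN2 ([4+1] annulation of a sulfur ylide with an o-quinone methide); the C2-symmetric sulfide should fix C2 through the ylide face and the anti addition mode should place the aryl groups trans, which sets C3 (any cis isomer is removed by chromatography).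

Step 8
Reactants: 12 (2S,3S)-4-bromo-3-(3,5-dimethoxyphenyl)-6-methoxy-2-(4-methoxyphenyl)-2,3-dihydro-1-benzofuran
Product: 14 [(2S,3S)-3-(3,5-dimethoxyphenyl)-6-methoxy-2-(4-methoxyphenyl)-2,3-dihydro-1-benzofuran-4-yl]boronic acid, via aryllithium 13 (not isolated)
Conditions: n-BuLi, THF, −78 °C; B(OiPr)3, −78 °C to rt; 1 M HCl
Reagents that add atoms: triisopropyl borate, CC(C)OB(OC(C)C)OC(C)C; water, O
Why: Bromine–lithium exchange at −78 °C should outrun any deprotonation, and the aryllithium is trapped by the borate (borylation via the ate complex, hydrolysed on work-up) without touching the stereocentres.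

Step 9
Reactants: 14 [(2S,3S)-3-(3,5-dimethoxyphenyl)-6-methoxy-2-(4-methoxyphenyl)-2,3-dihydro-1-benzofuran-4-yl]boronic acid
Product: 15 [(2S,3S)-3-(3,5-dimethoxyphenyl)-6-methoxy-2-(4-methoxyphenyl)-2,3-dihydro-1-benzofuran-4-yl](2,4,6-trimethylphenyl)iodonium trifluoromethanesulfonate
Conditions: MesI(OAc)2/TfOH (premixed), CH2Cl2, −30 °C; then 14, −30 to 0 °C
Reagents that add atoms: (diacetoxyiodo)mesitylene, CC(=O)OI(OC(C)=O)c1c(C)cc(C)cc1C; trifluoromethanesulfonic acid, OS(=O)(=O)C(F)(F)F
Why: Ipso boron-to-iodine aryl transfer to the triflate-activated trivalent iodine reagent (known synthesis of diaryliodonium triflates from arylboronic acids) is regiospecific at C4 and installs mesityl as the non-transferable group.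

Step 10
Reactants: 16 3-bromo-4-methoxybenzaldehyde; 17 4-methoxystyrene
Product: 18 (E)-4-methoxy-3-[2-(4-methoxyphenyl)ethenyl]benzaldehyde
Conditions: Pd(OAc)2 (2 mol %), P(o-tol)3, Et3N, DMF, 100 °C
Reagents that add atoms: none
Why: Mizoroki–Heck arylation of the terminal styrene carbon (syn insertion, syn β-hydride elimination) should give the (E)-stilbene, with the aldehyde inert.

Step 11
Reactants: 15 [(2S,3S)-3-(3,5-dimethoxyphenyl)-6-methoxy-2-(4-methoxyphenyl)-2,3-dihydro-1-benzofuran-4-yl](2,4,6-trimethylphenyl)iodonium trifluoromethanesulfonate; 18 (E)-4-methoxy-3-[2-(4-methoxyphenyl)ethenyl]benzaldehyde (3 equiv)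
Product: 20 hexa-O-methylvitisinol B (the target with all six phenols as methyl ethers; (2S,3S) in the dihydrofuran, (R) at Ca, (S) at Cb, the two bridge aryl groups trans), via benzylic cation 19 (not isolated)
Conditions: Cu(OTf)2 (10 mol %), 2,6-di-tert-butylpyridine (1.2 equiv), ClCH2CH2Cl, 50 °C
Reagents that add atoms: none
Why: Proposed new method: Cu(OTf)2 is reduced in situ to monovalent copper, which adds oxidatively to 15 and takes over the benzofuranyl group (the doubly ortho-substituted mesityl stays on iodine); the electrophilic trivalent aryl-copper species attacks the stilbene C=C at Ca, cation 19 forms at Cb, and C2 of ring B closes the ring by Friedel–Crafts alkylation with loss of a proton to the pyridine base. The closest known reaction type is the copper-catalysed carboarylation of alkynes and alkenes with diaryliodonium salts (electrophilic aryl transfer, then capture of the cation by an arene); new here is that the trapping arene sits on the transferred aryl group, so the alkene enters as the two-carbon partner of a formal (5+2) annulation. The seven-membered ring closes by intramolecular cation–arene attack, made possible because the five-atom unit from benzofuran C4 through C3a and C3 to C1 and C2 of ring B is held rigid by the dihydrofuran ring. Both new aryl–carbon bonds are made on the same face of the (E)-alkene by the two ends of that unit, which gives the trans diaryl relationship, and the alkene should dock with both aryl groups pseudo-equatorial and pointing away from the dihydrobenzofuran, so that the existing C3 centre sets (R) at Ca and (S) at Cb. The step needs regioselective aryl transfer to Ca and attack on the alkene in preference to arenes: the first is secured by the donor 4-methoxyphenyl group on Cb against the formyl-deactivated ring on Ca, the second by the excess of 18 and by the strain of the alternative fluorene-type closure onto ring B.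

Step 12
Reactants: 20 hexa-O-methylvitisinol B
Product: 21 vitisinol B
Conditions: BBr3 (excess), CH2Cl2, −78 to 0 °C; then MeOH, H2O
Reagents that add atoms: none
Why: Lewis acid-mediated cleavage of the six aryl methyl ethers (BBr3 demethylation) at low temperature should leave the dihydrofuran C–O bond and the four stereocentres intact, and the aldehyde is returned on hydrolytic work-up.

Compound list
1 | 2-bromo-4,6-dimethoxybenzaldehyde | COc1cc(Br)c(C=O)c(OC)c1 | starting material
2 | 2-bromo-6-hydroxy-4-methoxybenzaldehyde | COc1cc(O)c(C=O)c(Br)c1 | intermediate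
3 | 3,5-dimethoxyphenylmagnesium chloride | COc1cc(OC)cc([Mg]Cl)c1 | starting material
4 | rac-3-bromo-2-[(3,5-dimethoxyphenyl)(hydroxy)methyl]-5-methoxyphenol | COc1cc(O)c(C(O)c2cc(OC)cc(OC)c2)c(Br)c1 | intermediate
5 | rac-3-bromo-2-[(3,5-dimethoxyphenyl)(4-methylbenzenesulfonyl)methyl]-5-methoxyphenol | COc1cc(O)c(C(c2cc(OC)cc(OC)c2)S(=O)(=O)c2ccc(C)cc2)c(Br)c1 | intermediate
6 | (2R,5R)-hexane-2,5-diol | C[C@@H](O)CC[C@@H](C)O | starting material
7 | (2R,5R)-hexane-2,5-diyl dimethanesulfonate | C[C@@H](OS(C)(=O)=O)CC[C@@H](C)OS(C)(=O)=O | intermediate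
8 | (2S,5S)-2,5-dimethylthiolane | C[C@H]1CC[C@H](C)S1 | intermediate
9 | 4-methoxybenzyl bromide | COc1ccc(CBr)cc1 | starting material
10 | (2S,5S)-1-(4-methoxybenzyl)-2,5-dimethylthiolan-1-ium tetrafluoroborate | C[C@H]1CC[C@H](C)[S+]1Cc1ccc(OC)cc1.F[B-](F)(F)F | intermediate
11 | (6E)-5-bromo-6-[(3,5-dimethoxyphenyl)methylidene]-3-methoxycyclohexa-2,4-dien-1-one (o-quinone methide) | O=C1C=C(OC)C=C(Br)/C1=C/c1cc(OC)cc(OC)c1 | intermediate (not isolated)
12 | (2S,3S)-4-bromo-3-(3,5-dimethoxyphenyl)-6-methoxy-2-(4-methoxyphenyl)-2,3-dihydro-1-benzofuran | Brc1cc(OC)cc2c1[C@H](c1cc(OC)cc(OC)c1)[C@@H](c1ccc(OC)cc1)O2 | intermediate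
13 | [(2S,3S)-3-(3,5-dimethoxyphenyl)-6-methoxy-2-(4-methoxyphenyl)-2,3-dihydro-1-benzofuran-4-yl]lithium | [Li]c1cc(OC)cc2c1[C@H](c1cc(OC)cc(OC)c1)[C@@H](c1ccc(OC)cc1)O2 | intermediate (not isolated)
14 | [(2S,3S)-3-(3,5-dimethoxyphenyl)-6-methoxy-2-(4-methoxyphenyl)-2,3-dihydro-1-benzofuran-4-yl]boronic acid | OB(O)c1cc(OC)cc2c1[C@H](c1cc(OC)cc(OC)c1)[C@@H](c1ccc(OC)cc1)O2 | intermediate
15 | [(2S,3S)-3-(3,5-dimethoxyphenyl)-6-methoxy-2-(4-methoxyphenyl)-2,3-dihydro-1-benzofuran-4-yl](2,4,6-trimethylphenyl)iodonium trifluoromethanesulfonate | Cc1cc(C)c([I+]c2cc(OC)cc3c2[C@H](c2cc(OC)cc(OC)c2)[C@@H](c2ccc(OC)cc2)O3)c(C)c1.[O-]S(=O)(=O)C(F)(F)F | intermediate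
16 | 3-bromo-4-methoxybenzaldehyde | O=Cc1ccc(OC)c(Br)c1 | starting material
17 | 4-methoxystyrene | C=Cc1ccc(OC)cc1 | starting material
18 | (E)-4-methoxy-3-[2-(4-methoxyphenyl)ethenyl]benzaldehyde | O=Cc1ccc(OC)c(/C=C/c2ccc(OC)cc2)c1 | intermediate
19 | 4-methoxybenzylic cation at Cb after aryl transfer to Ca, as its triflate | O=Cc1ccc(OC)c([C@H]([CH+]c2ccc(OC)cc2)c2cc(OC)cc3c2[C@H](c2cc(OC)cc(OC)c2)[C@@H](c2ccc(OC)cc2)O3)c1.[O-]S(=O)(=O)C(F)(F)F | intermediate (not isolated)
20 | hexa-O-methylvitisinol B | O=Cc1ccc(OC)c([C@H]2c3cc(OC)cc4c3[C@H](c3cc(OC)cc(OC)c3[C@@H]2c2ccc(OC)cc2)[C@@H](c2ccc(OC)cc2)O4)c1 | intermediate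
21 | vitisinol B | O=Cc1ccc(O)c([C@H]2c3cc(O)cc4c3[C@H](c3cc(O)cc(O)c3[C@@H]2c2ccc(O)cc2)[C@@H](c2ccc(O)cc2)O4)c1 | target

Total step count: 12. Longest linear sequence: 8 steps (1, 2, 3, 7, 8, 9, 11, 12).

Steps most likely to fail

Step 11. The aryl-copper species may arylate arene rings instead of the alkene (oligomerisation through ring B), the cation may lose a proton before ring closure, or the alkene face may be poorly differentiated. The fallback uses known chemistry, sets out from 12 and 16 and returns at 20. Acetalisation of 16 (ethane-1,2-diol, TsOH, toluene, reflux) should give the bromo acetal F1. Palladium-catalysed ketone α-arylation of 4'-methoxyacetophenone with it (Pd2(dba)3, XPhos, NaOtBu, toluene, 80 °C) should give the deoxybenzoin F2. A second α-arylation of this ketone with bromide 12 under the same conditions should make the C4–Ca bond and give the triaryl ketone F3 as epimers at Ca. NaBH4 in MeOH/THF should give the carbinol F4. TFA in CH2Cl2 should then ionise the 4-methoxybenzylic alcohol at Cb, ring B closes the seven-membered ring by Friedel–Crafts alkylation, and aqueous acid frees the aldehyde to give 20.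

Step 9. Ring B may attack the activated iodine reagent in competition with boron-to-iodine transfer, or the acid may open the dihydrofuran. The fallback replaces the acid-promoted transfer by a neutral tin-to-iodine exchange, sets out from 12 and returns at 15. Bromine–lithium exchange (n-BuLi, THF, −78 °C) and quenching with Bu3SnCl should give the arylstannane F5. [Hydroxy(tosyloxy)iodo]mesitylene in CH2Cl2 at 0 °C should give the iodonium tosylate F6, and washing with aqueous NaOTf should give triflate 15.

Step 7. The trans/cis ratio or the enantiofacial selectivity of the ylide addition may be poor, the phenoxide may be O-benzylated by the sulfonium salt, or the quinone methide may dimerise. The fallback replaces asymmetric induction by resolution, sets out from 5 and 9 and returns at 12. Alkylation of thiolane with 9 (AgBF4, CH2Cl2) should give the achiral sulfonium salt F7. The same [4+1] annulation with 5 (Cs2CO3, MeCN) should give the racemic trans-dihydrobenzofuran, that is 12 together with its (2R,3R)-enantiomer F8. Preparative chromatography on a chiral stationary phase should then give 12.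

Further compounds
F1 | step 11 | 2-(3-bromo-4-methoxyphenyl)-1,3-dioxolane | COc1ccc(cc1Br)C1OCCO1
F2 | step 11 | 2-[5-(1,3-dioxolan-2-yl)-2-methoxyphenyl]-1-(4-methoxyphenyl)ethan-1-one | COc1ccc(cc1)C(=O)Cc1cc(ccc1OC)C1OCCO1
F3 | step 11 | 2-[(2S,3S)-3-(3,5-dimethoxyphenyl)-6-methoxy-2-(4-methoxyphenyl)-2,3-dihydro-1-benzofuran-4-yl]-2-[5-(1,3-dioxolan-2-yl)-2-methoxyphenyl]-1-(4-methoxyphenyl)ethan-1-one (epimers at C2 of the ethanone) | COc1ccc(cc1)C(=O)C(c1cc(ccc1OC)C1OCCO1)c1cc(OC)cc2c1[C@H](c1cc(OC)cc(OC)c1)[C@@H](c1ccc(OC)cc1)O2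
F4 | step 11 | 2-[(2S,3S)-3-(3,5-dimethoxyphenyl)-6-methoxy-2-(4-methoxyphenyl)-2,3-dihydro-1-benzofuran-4-yl]-2-[5-(1,3-dioxolan-2-yl)-2-methoxyphenyl]-1-(4-methoxyphenyl)ethan-1-ol (diastereomer mixture) | COc1ccc(cc1)C(O)C(c1cc(ccc1OC)C1OCCO1)c1cc(OC)cc2c1[C@H](c1cc(OC)cc(OC)c1)[C@@H](c1ccc(OC)cc1)O2
F5 | step 9 | tributyl[(2S,3S)-3-(3,5-dimethoxyphenyl)-6-methoxy-2-(4-methoxyphenyl)-2,3-dihydro-1-benzofuran-4-yl]stannane | CCCC[Sn](CCCC)(CCCC)c1cc(OC)cc2c1[C@H](c1cc(OC)cc(OC)c1)[C@@H](c1ccc(OC)cc1)O2
F6 | step 9 | [(2S,3S)-3-(3,5-dimethoxyphenyl)-6-methoxy-2-(4-methoxyphenyl)-2,3-dihydro-1-benzofuran-4-yl](2,4,6-trimethylphenyl)iodonium 4-methylbenzenesulfonate | Cc1cc(C)c([I+]c2cc(OC)cc3c2[C@H](c2cc(OC)cc(OC)c2)[C@@H](c2ccc(OC)cc2)O3)c(C)c1.Cc1ccc(cc1)S(=O)(=O)[O-]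
F7 | step 7 | 1-(4-methoxybenzyl)thiolan-1-ium tetrafluoroborate | COc1ccc(C[S+]2CCCC2)cc1.F[B-](F)(F)F
F8 | step 7 | (2R,3R)-4-bromo-3-(3,5-dimethoxyphenyl)-6-methoxy-2-(4-methoxyphenyl)-2,3-dihydro-1-benzofuran | Brc1cc(OC)cc2c1[C@@H](c1cc(OC)cc(OC)c1)[C@H](c1ccc(OC)cc1)O2
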